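**Plan**
Retrosynthesis: the two aryl–indolyl bonds at C5 and C8 of the chromene are cut first, then the pyran ring at C4–C4a and C2–C3, then O1–C2; this leads to 2,5-dibromo-3-methoxyhydroquinone and on to 2,5-dibromoanisole.
Forward: the benzene ring is bought; its two further oxygens come from directed lithiation–hydroxylation and Teuber para-oxidation; O1 is alkylated with an isobutyrate; the pyran ring arises in the key step; both indoles are joined last by a double Suzuki–Miyaura coupling.
Enabling feature: C2 is a fully substituted carbon on the ring oxygen O1 (a 2-aryloxyisobutyric acid releases it as a tertiary α-oxy radical), C3 and C4 are two unsubstituted sp2 carbons (acetylene), and C4a is the only unsubstituted ortho carbon of the pentasubstituted benzene ring.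
The indoles follow the key step because an indol-3-yl group at C8 would place its C2=C3 bond within six-membered reach of the C2 radical; bromine holds C5 and C8 until then.
Stereochemistry: the target has no stereocentre; the cis C3=C4 bond is fixed by the ring.

Key step: step 7

Remark: compounds 1, 7, 12 and 14 are taken as commercial, and acetylene is used as purified gas at atmospheric pressure.

**Step 1**
Reactants: 1 2,5-dibromoanisole (1,4-dibromo-2-methoxybenzene)
Product: 4 3,6-dibromo-2-methoxyphenol, via aryllithium 2 (not isolated), via lithium arylborate 3 (not isolated)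
Conditions: LiN(iPr)2, B(OiPr)3 (present from the start), THF, –78 °C to 0 °C; then AcOH, 30% H2O2, 0 °C to rt
Reagents that add atoms: hydrogen peroxide, OO
Why: LiN(iPr)2 should remove the most acidic ring proton, the one between the methoxy group and a bromine (directed ortho-metalation), in situ borate capture suppresses halogen dance and aryne formation, and peroxide oxidation of the C–B bond gives the phenol (lithiation–borylation–oxidation).

**Step 2**
Reactants: 4 3,6-dibromo-2-methoxyphenol
Product: 6 2,5-dibromo-3-methoxybenzene-1,4-diol, via dibromomethoxyquinone 5 (not isolated)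
Conditions: (KSO3)2NO, KH2PO4, H2O/acetone, rt; then aqueous Na2S2O4, EtOAc, rt, under argon
Reagents that add atoms: potassium nitrosodisulfonate (KSO3)2NO, [O]N(S(=O)(=O)[O-])S(=O)(=O)[O-].[K+].[K+]
Why: Teuber oxidation of a phenol with both ortho positions blocked and the para position free should give the para-quinone, and dithionite returns the hydroquinone, so the new oxygen enters at the future O1 position.

**Step 3**
Reactants: 6 2,5-dibromo-3-methoxybenzene-1,4-diol; 7 tert-butyl 2-bromo-2-methylpropanoate
Product: 8 tert-butyl 2-(2,5-dibromo-4-hydroxy-3-methoxyphenoxy)-2-methylpropanoate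
Conditions: K2CO3 (1.1 equiv), 7 (1.2 equiv), degassed DMF, 50 °C, argon
Reagents that add atoms: none
Why: Williamson-type alkylation of the phenoxide by the tertiary α-bromo ester is highly sensitive to ortho hindrance, so it should take place at the hydroxyl flanked by bromine and hydrogen and not at the one flanked by methoxy and bromine.

**Step 4**
Reactants: 8 tert-butyl 2-(2,5-dibromo-4-hydroxy-3-methoxyphenoxy)-2-methylpropanoate
Product: 9 tert-butyl 2-{2,5-dibromo-4-[(tert-butyldimethylsilyl)oxy]-3-methoxyphenoxy}-2-methylpropanoate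
Conditions: TBSCl, imidazole, DMAP (cat.), DMF, 40 °C
Reagents that add atoms: tert-butyldimethylsilyl chloride, CC(C)(C)[Si](C)(C)Cl
Why: Standard silylation of the remaining phenol removes the O–H that would act as hydrogen-atom donor and oxidisable phenoxide in step 7.

**Step 5**
Reactants: 9 tert-butyl 2-{2,5-dibromo-4-[(tert-butyldimethylsilyl)oxy]-3-methoxyphenoxy}-2-methylpropanoate
Product: 10 2-{2,5-dibromo-4-[(tert-butyldimethylsilyl)oxy]-3-methoxyphenoxy}-2-methylpropanoic acid
Conditions: TFA/CH2Cl2 (1:4), 0 °C to rt
Reagents that add atoms: none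
Why: Acidolysis of the tert-butyl ester with loss of isobutene should leave the hindered aryl silyl ether and the aryl bromides untouched, since phenolic silyl ethers resist anhydrous acid.

**Step 6**
Reactants: 10 2-{2,5-dibromo-4-[(tert-butyldimethylsilyl)oxy]-3-methoxyphenoxy}-2-methylpropanoic acid
Product: 11 1,3-dioxoisoindolin-2-yl 2-{2,5-dibromo-4-[(tert-butyldimethylsilyl)oxy]-3-methoxyphenoxy}-2-methylpropanoate
Conditions: N-hydroxyphthalimide, N,N'-diisopropylcarbodiimide, DMAP (cat.), CH2Cl2, rt
Reagents that add atoms: N-hydroxyphthalimide, ON1C(=O)c2ccccc2C1=O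
Why: Carbodiimide esterification converts the α-aryloxy acid into its redox-active N-acyloxyphthalimide, a routine operation for fibrate-type acids.

**Step 7**
Reactants: 11 1,3-dioxoisoindolin-2-yl 2-{2,5-dibromo-4-[(tert-butyldimethylsilyl)oxy]-3-methoxyphenoxy}-2-methylpropanoate; 12 acetylene
Product: 13 5,8-dibromo-6-[(tert-butyldimethylsilyl)oxy]-7-methoxy-2,2-dimethyl-2H-chromene
Conditions: fac-Ir(ppy)3 (1 mol %), acetylene (1 atm, solution presaturated), degassed DMSO, blue LEDs (450 nm), rt
Reagents that add atoms: none
Why: Proposed new method: photoexcited fac-Ir(ppy)3 transfers one electron to the N-acyloxyphthalimide, which loses CO2 and phthalimide anion to give the tertiary α-aryloxy radical at C2; this adds to acetylene, the vinyl radical at C4 attacks C4a, and the cyclohexadienyl radical is oxidised by the tetravalent iridium complex and deprotonated by phthalimide anion, so the whole is redox-neutral. The closest known reaction types are photoredox decarboxylative radical addition–cyclisation cascades of N-acyloxyphthalimides that end in homolytic aromatic substitution (oxindoles from N-arylacrylamides, phenanthridines from 2-isocyanobiaryls) and radical additions of α-oxy radicals to acetylene; new is the pairing of an α-aryloxyalkyl radical with acetylene to build a 2H-chromene. The pyran ring closes in a six-membered ortho mode (6-exo-trig counted on the C4a=C5 Kekulé bond), whereas five-membered ipso attack at C8a is reversible because its only exit would be an alkoxyl radical. No stereocentre is formed; the cis C3=C4 geometry follows from the fast inversion of the vinyl radical and from the ring. The step needs site selectivity for C4a and capture of the C2 radical by acetylene before anything else: the bromine at C8 blocks the second ortho carbon without offering a π bond to the C2 radical, the silyl ether removes the phenolic O–H as hydrogen-atom donor and as oxidisable phenoxide, and a saturated acetylene solution should outrun oxidation of the tertiary radical by the small stationary amount of tetravalent iridium.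

**Step 8**
Reactants: 13 5,8-dibromo-6-[(tert-butyldimethylsilyl)oxy]-7-methoxy-2,2-dimethyl-2H-chromene; 14 tert-butyl 3-(4,4,5,5-tetramethyl-1,3,2-dioxaborolan-2-yl)-1H-indole-1-carboxylate
Product: 15 di-tert-butyl 3,3'-{6-[(tert-butyldimethylsilyl)oxy]-7-methoxy-2,2-dimethyl-2H-chromene-5,8-diyl}bis(1H-indole-1-carboxylate)
Conditions: 14 (3 equiv), Pd(OAc)2 (10 mol %), SPhos (20 mol %), K3PO4, toluene/H2O (10:1), 90 °C
Reagents that add atoms: none
Why: Double Suzuki–Miyaura coupling with a dialkylbiarylphosphine on zerovalent palladium is suited to di-ortho-substituted, electron-rich aryl bromides, excess boronate offsets protodeboronation, and early loss of a silyl or Boc group would be harmless because step 9 removes them all.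

**Step 9**
Reactants: 15 di-tert-butyl 3,3'-{6-[(tert-butyldimethylsilyl)oxy]-7-methoxy-2,2-dimethyl-2H-chromene-5,8-diyl}bis(1H-indole-1-carboxylate)
Product: 16 kumbicin C (5,8-di(1H-indol-3-yl)-7-methoxy-2,2-dimethyl-2H-chromen-6-ol)
Conditions: K2CO3, degassed MeOH/THF, 60 °C, argon
Reagents that add atoms: none
Why: Carbonate-mediated methanolysis should cleave the aryl silyl ether and both indole N-Boc groups (activated as N-acylindoles) in one operation, while the 2,2-dimethylchromene is stable to base.

**Compound list**
1 | 2,5-dibromoanisole (1,4-dibromo-2-methoxybenzene) | COc1cc(Br)ccc1Br | starting material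
2 | (3,6-dibromo-2-methoxyphenyl)lithium | [Li]c1c(Br)ccc(Br)c1OC | intermediate
3 | lithium (3,6-dibromo-2-methoxyphenyl)tri(propan-2-yloxy)borate | [Li+].COc1c(Br)ccc(Br)c1[B-](OC(C)C)(OC(C)C)OC(C)C | intermediate
4 | 3,6-dibromo-2-methoxyphenol | COc1c(O)c(Br)ccc1Br | intermediate
5 | 2,5-dibromo-3-methoxycyclohexa-2,5-diene-1,4-dione | COC1=C(Br)C(=O)C=C(Br)C1=O | intermediate
6 | 2,5-dibromo-3-methoxybenzene-1,4-diol | COc1c(O)c(Br)cc(O)c1Br | intermediate
7 | tert-butyl 2-bromo-2-methylpropanoate | CC(C)(Br)C(=O)OC(C)(C)C | starting material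
8 | tert-butyl 2-(2,5-dibromo-4-hydroxy-3-methoxyphenoxy)-2-methylpropanoate | COc1c(O)c(Br)cc(OC(C)(C)C(=O)OC(C)(C)C)c1Br | intermediate
9 | tert-butyl 2-{2,5-dibromo-4-[(tert-butyldimethylsilyl)oxy]-3-methoxyphenoxy}-2-methylpropanoate | COc1c(O[Si](C)(C)C(C)(C)C)c(Br)cc(OC(C)(C)C(=O)OC(C)(C)C)c1Br | intermediate
10 | 2-{2,5-dibromo-4-[(tert-butyldimethylsilyl)oxy]-3-methoxyphenoxy}-2-methylpropanoic acid | COc1c(O[Si](C)(C)C(C)(C)C)c(Br)cc(OC(C)(C)C(=O)O)c1Br | intermediate
11 | 1,3-dioxoisoindolin-2-yl 2-{2,5-dibromo-4-[(tert-butyldimethylsilyl)oxy]-3-methoxyphenoxy}-2-methylpropanoate | COc1c(O[Si](C)(C)C(C)(C)C)c(Br)cc(OC(C)(C)C(=O)ON2C(=O)c3ccccc3C2=O)c1Br | intermediate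
12 | acetylene | C#C | starting material
13 | 5,8-dibromo-6-[(tert-butyldimethylsilyl)oxy]-7-methoxy-2,2-dimethyl-2H-chromene | COc1c(O[Si](C)(C)C(C)(C)C)c(Br)c2c(c1Br)OC(C)(C)C=C2 | intermediate
14 | tert-butyl 3-(4,4,5,5-tetramethyl-1,3,2-dioxaborolan-2-yl)-1H-indole-1-carboxylate | CC(C)(C)OC(=O)n1cc(B2OC(C)(C)C(C)(C)O2)c2ccccc21 | starting material
15 | di-tert-butyl 3,3'-{6-[(tert-butyldimethylsilyl)oxy]-7-methoxy-2,2-dimethyl-2H-chromene-5,8-diyl}bis(1H-indole-1-carboxylate) | COc1c(O[Si](C)(C)C(C)(C)C)c(-c2cn(C(=O)OC(C)(C)C)c3ccccc23)c2c(c1-c1cn(C(=O)OC(C)(C)C)c3ccccc13)OC(C)(C)C=C2 | intermediate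
16 | kumbicin C (5,8-di(1H-indol-3-yl)-7-methoxy-2,2-dimethyl-2H-chromen-6-ol) | COc1c(O)c(-c2c[nH]c3ccccc23)c2c(c1-c1c[nH]c3ccccc13)OC(C)(C)C=C2 | target

**Step count**
Total steps: 9. Longest linear sequence: 9 steps (1 to 16).

**Steps most likely to fail**

Step 7. The tertiary C2 radical may be oxidised by the tetravalent iridium complex to an oxocarbenium ion, or reduced, before it meets acetylene. The vinyl radical may also pick up a hydrogen atom before ring closure, or attack the bromine-bearing ortho carbon. The fallback is the classical chromene construction and sets out from 6. O-Propargylation with 3-chloro-3-methylbut-1-yne (CuCl2·2H2O cat., DBU, MeCN, 0 °C) at the less hindered hydroxyl should give 3,6-dibromo-2-methoxy-4-[(2-methylbut-3-yn-2-yl)oxy]phenol F1. Silylation (TBSCl, imidazole, DMF) should give tert-butyl{3,6-dibromo-2-methoxy-4-[(2-methylbut-3-yn-2-yl)oxy]phenoxy}dimethylsilane F2. Heating F2 in N,N-diethylaniline at 160 °C (aryl propargyl ether Claisen rearrangement, 1,5-hydrogen shift, oxa-6π electrocyclisation at the only free ortho carbon) should give the chromene, so the fallback comes back to the route at 13.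

Step 3. Site selectivity between the two hydroxyls may be poor, and dialkylation, elimination of HBr from the tertiary bromide and air oxidation of the hydroquinone monoanion may compete. The fallback fixes the two oxygens by their origin and sets out from 4. Duff formylation (hexamethylenetetramine, TFA, 80 °C, then aqueous HCl) at the only position para to the hydroxyl should give 2,5-dibromo-4-hydroxy-3-methoxybenzaldehyde F3. Silylation (TBSCl, imidazole) should give 2,5-dibromo-4-[(tert-butyldimethylsilyl)oxy]-3-methoxybenzaldehyde F4. Baeyer–Villiger oxidation (mCPBA, CH2Cl2) should give 2,5-dibromo-4-[(tert-butyldimethylsilyl)oxy]-3-methoxyphenyl formate F5, and brief methanolysis (NaHCO3, MeOH) should give 2,5-dibromo-4-[(tert-butyldimethylsilyl)oxy]-3-methoxyphenol F6. Alkylation of this single free phenol with 7 (K2CO3, MeCN, 60 °C) comes back to the route at 9.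

Step 8. Protodeboronation of the indol-3-ylboronate may outrun transmetalation at the two hindered, electron-rich C–Br bonds, and the second coupling may stall. The fallback is an anhydrous Negishi coupling and sets out from 13. Commercial tert-butyl 3-iodo-1H-indole-1-carboxylate with i-PrMgCl·LiCl (THF, –40 °C) should give [1-(tert-butoxycarbonyl)-1H-indol-3-yl]magnesium chloride F7. ZnCl2 should convert it into [1-(tert-butoxycarbonyl)-1H-indol-3-yl]zinc chloride F8. Coupling of F8 with 13 (Pd(OAc)2, SPhos, THF, 60 °C) comes back to the route at 15.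

**Further compounds**
F1 | step 7 | 3,6-dibromo-2-methoxy-4-[(2-methylbut-3-yn-2-yl)oxy]phenol | COc1c(O)c(Br)cc(OC(C)(C)C#C)c1Br
F2 | step 7 | tert-butyl{3,6-dibromo-2-methoxy-4-[(2-methylbut-3-yn-2-yl)oxy]phenoxy}dimethylsilane | COc1c(O[Si](C)(C)C(C)(C)C)c(Br)cc(OC(C)(C)C#C)c1Br
F3 | step 3 | 2,5-dibromo-4-hydroxy-3-methoxybenzaldehyde | COc1c(O)c(Br)cc(C=O)c1Br
F4 | step 3 | 2,5-dibromo-4-[(tert-butyldimethylsilyl)oxy]-3-methoxybenzaldehyde | COc1c(O[Si](C)(C)C(C)(C)C)c(Br)cc(C=O)c1Br
F5 | step 3 | 2,5-dibromo-4-[(tert-butyldimethylsilyl)oxy]-3-methoxyphenyl formate | COc1c(O[Si](C)(C)C(C)(C)C)c(Br)cc(OC=O)c1Br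
F6 | step 3 | 2,5-dibromo-4-[(tert-butyldimethylsilyl)oxy]-3-methoxyphenol | COc1c(O[Si](C)(C)C(C)(C)C)c(Br)cc(O)c1Br
F7 | step 8 | [1-(tert-butoxycarbonyl)-1H-indol-3-yl]magnesium chloride | CC(C)(C)OC(=O)n1cc([Mg]Cl)c2ccccc21
F8 | step 8 | [1-(tert-butoxycarbonyl)-1H-indol-3-yl]zinc chloride | CC(C)(C)OC(=O)n1cc([Zn]Cl)c2ccccc21
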